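The numbers stand for no real mixture; the result is computed.

Take the dissolving of solid E as the tap of these flasks, and ask how long the solid can keep it running.

    2 G → G2 (k1 = 0.0216 M⁻¹ s⁻¹)
    G + L → G.L (k2 = 0.00190 M⁻¹ s⁻¹)
    E ⇌ G, rate k3*(cs3 - [G]) while solid is left; crystals form when [G] > cs3 (cs3 = 3.2 mM, k3 = 1.09 × 10⁻⁵ s⁻¹)
    L → X (k4 = 1.94 × 10⁻⁵ s⁻¹)

common to all: L 0.0234 M; time 5.0 h
- Monday's: E 0.0050 M
- Thursday's: E 0.010 M
- Sunday's: E 0.020 M

- percentages count the E that a species holds: one G2 counts as two
- where a step has two of a species, its rate is k times that concentration squared, and two are used at each turn
- solid, in amounts per volume of the solution: E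
- at the start none of E is in solution
- "hardly changes" means that all values lie within two and a half points (for a concentration: within two and a half percent of the largest)
- run time (Monday's): 5.0 h

- share of G.L in all that became G.L or G2 for Monday's, Thursday's, Sunday's, in this order
- how that number moves from the first to the last of them (falls, then rises / rises, then falls / hardly changes / rises all the way / falls all the way)

The solid enters the dissolving rate through one condition, that some of it is left, so the step is zero-order in the solid. Its rate is highest with no G in solution, which gives a ceiling:

  ceiling = dissolution coefficient × solubility = 1.09 × 10⁻⁵ s⁻¹ × 3.2 mM = 0.126 mM h⁻¹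

  clearing time = E charged / ceiling; Monday's: 0.0050 M / 0.126 mM h⁻¹ = 39.8 h

This clearing time, the charge of E divided by the ceiling, is how long the solid lasts if it dissolves at the ceiling throughout, and the real dissolving can go no faster.

The charge is the first setting to turn, and the clearing time grows with it:

    Thursday's: 79.6 h; Sunday's: 159 h

Thursday's clearing time is twice Monday's.

Monday's clearing time is the shortest of these, yet it is longer than the run of 5.0 h, so by hand solid stands to the end in each recipe and the charge drops out of the rate equations. The concentrations of G, L, G.L and G2 then follow one course in Monday's, Thursday's and Sunday's, and the share of G.L comes out equal, though this reckoning gives no value for it.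

The run time is the second setting. At 50.0 h Monday's clearing time has passed while Thursday's has not, so by hand the solid can be gone from Monday's flask but not from Thursday's.

The forecast gives 74.5%, 74.5% and 74.5%, hence hardly changes, with the words “The E loading therefore has no effect”; it took the value itself from stepping the rate equation by hand.

The simulation gives 74.5%, 74.5% and 74.5%: hardly changes.

Monday's clearing time of 39.8 h stands against the run of 5.0 h in what the flask shows: after 5.00 h E holds 88.3% of its charge, above the 87.4% that the ceiling allows, and by 50.0 h, past that clearing time, Monday's E stands at 0%. Thursday's flask, with a clearing time of 79.6 h, still holds E at 50.0 h, namely 49.5% of its charge, above the 37.2% that its ceiling allows.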